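**Retrosynthetic overview** (target numbered as spiro[5.5]undec-1-ene; ring A = C1–C6, ring B = C6–C11)
- Endgame: the C4–Br bond comes from the (S)-homoallylic alcohol by SN2 inversion, the alcohol from the β,γ-enone by reagent-controlled reduction, and the enone from a β-ethoxy ketone by loss of EtOH and kinetic deconjugation.
- Key disconnection: ring A is cut at C1–C2 and C5–C6 in a strain-release formal [4+2] between 3-ethoxy-2,2-dimethylcyclobutanone (supplies C2, C3, C4, C5) and the exocyclic ethylidene group of ring B (supplies C1 with its methyl group and C6).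
- Enabling feature: in ring A the gem-dimethyl carbon C5 is flanked by the heteroatom-bearing C4, and C2 stands 1,3 to C4. The unit C5–C4(=O)–C3–C2(OEt) is therefore the opened form (enolate carbon C5, oxocarbenium carbon C2) of the dimethylketene/ethyl vinyl ether cyclobutanone, and the spiro atom C6 is a fully alkylated ring-B carbon that can carry a tertiary cation.
- Ring B is taken intact from (R)-limonene: Markovnikov, trans-diaxial BrCl addition sets C8 and C9, the isopropenyl group is cut down to ethylidene, and the axial C8–Br then directs the spiro centre C6. Order of ring formation: ring B (chiral pool), the temporary cyclobutanone ring, then ring A in the key step.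

Key step: step 6

Remark: the enol triflate and the ethylidene alkene are E/Z mixtures, and the key-step adduct and the derived enone are mixtures at ring-A carbons that later become sp2. Their SMILES leave these elements open, which is without consequence because the spiro carbon passes through a planar cation and the other centres are erased.

Step 1
Reactants: 1 isobutyryl chloride (2-methylpropanoyl chloride); 2 ethyl vinyl ether
Product: 4 3-ethoxy-2,2-dimethylcyclobutan-1-one (racemic), via dimethylketene 3 (not isolated)
Conditions: Et3N (1.2 equiv), MeCN, reflux, ethyl vinyl ether in excess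
Reagents that add atoms: none
Why: Et3N dehydrochlorinates 1 to dimethylketene, which should undergo the thermal ketene–enol ether [2+2] cycloaddition with the ketene carbonyl carbon bonding to the CH2 terminus of 2; the single stereocentre is racemic and is destroyed in step 7.

Step 2
Reactants: 5 (R)-(+)-limonene
Product: 6 (1S,2S,4R)-2-bromo-1-chloro-1-methyl-4-(prop-1-en-2-yl)cyclohexane
Conditions: NBS (1.0 equiv), HCl (1.0 equiv, 2 M in Et2O), CH2Cl2, −78 °C
Reagents that add atoms: N-bromosuccinimide (O=C1CCC(=O)N1Br); hydrogen chloride (Cl)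
Why: BrCl formed in situ should add anti to the more electron-rich trisubstituted ring alkene with chloride at the tertiary carbon (Markovnikov), and only the bromonium ion whose Markovnikov opening is trans-diaxial with isopropenyl equatorial (Fürst–Plattner rule) opens readily, so the C4 stereocentre should place Cl cis and Br trans to the isopropenyl group, as in the bromohydrin formation of limonene.

Step 3
Reactants: 6 (1S,2S,4R)-2-bromo-1-chloro-1-methyl-4-(prop-1-en-2-yl)cyclohexane
Product: 7 1-[(1R,3S,4S)-3-bromo-4-chloro-4-methylcyclohexyl]ethan-1-one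
Conditions: O3, CH2Cl2/MeOH, −78 °C; then Me2S, −78 °C to rt
Reagents that add atoms: ozone ([O-][O+]=O)
Why: Ozonolysis of the only remaining alkene with reductive work-up should give the methyl ketone; the alkyl halides are inert and no stereocentre is formed.

Step 4
Reactants: 7 1-[(1R,3S,4S)-3-bromo-4-chloro-4-methylcyclohexyl]ethan-1-one
Product: 8 1-[(3S,4S)-3-bromo-4-chloro-4-methylcyclohexylidene]ethyl trifluoromethanesulfonate (E/Z mixture)
Conditions: Tf2O, 2,6-di-tert-butyl-4-methylpyridine, CH2Cl2, 0 °C to rt
Reagents that add atoms: trifluoromethanesulfonic anhydride (O=S(=O)(OS(=O)(=O)C(F)(F)F)C(F)(F)F)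
Why: O-Triflation of the ketone and loss of the tertiary α-proton from the triflyloxycarbenium ion (enol triflate formation) should give mainly the more substituted enol triflate, as with isopropyl methyl ketone; the ring stereocentre next to the carbonyl is erased on purpose.

Step 5
Reactants: 8 1-[(3S,4S)-3-bromo-4-chloro-4-methylcyclohexylidene]ethyl trifluoromethanesulfonate
Product: 9 (1S,2S)-2-bromo-1-chloro-4-ethylidene-1-methylcyclohexane (E/Z mixture)
Conditions: Pd(OAc)2 (5 mol %), PPh3 (10 mol %), HCO2H, Bu3N, DMF, 60 °C
Reagents that add atoms: none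
Why: Palladium-catalysed formate reduction of the enol triflate (oxidative addition to zerovalent palladium, formate exchange, decarboxylation, reductive elimination) should fix the double bond in the exocyclic position; the unactivated secondary bromide and tertiary chloride should not add oxidatively to the Pd–PPh3 catalyst.

Step 6
Reactants: 4 3-ethoxy-2,2-dimethylcyclobutan-1-one; 9 (1S,2S)-2-bromo-1-chloro-4-ethylidene-1-methylcyclohexane
Product: 10 (6R,8S,9S)-8-bromo-9-chloro-4-ethoxy-1,1,5,9-tetramethylspiro[5.5]undecan-2-one (mixture at C4 and C5)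
Conditions: SnCl4 (0.3 equiv), 2,6-di-tert-butylpyridine (0.1 equiv), CH2Cl2, −78 to −45 °C; then aq NaHCO3
Reagents that add atoms: none
Why: Proposed new method: SnCl4 binds the carbonyl of 4 and, driven by release of the four-membered-ring strain and the push of the ethoxy group, cleaves the more substituted C2–C3 bond to a 1,4-zwitterion (tin enolate of an isopropyl ketone and ethoxycarbenium ion), the CH(CH3) terminus of 9 adds to the oxocarbenium carbon in the Markovnikov sense (first bond) and the gem-dimethyl enolate carbon then closes onto the tertiary ring-B cation so formed (second bond, between two fully substituted carbons), so that 10 holds every atom of 4 and 9. The closest known reaction type is the Lewis-acid-promoted formal [4+2] cycloaddition of 3-alkoxycyclobutanones with allylsilanes, silyl enol ethers and aldehydes, together with the α-tert-alkylation of enolates by tertiary cations; new is an unactivated trisubstituted alkene as the intermolecular two-carbon partner. Ring A closes as a stepwise polar formal [4+2] annulation, the second bond forming by 6-(enolendo) ion-pair collapse of the C-enolate onto the cyclohexyl cation. The spiro centre (6R) is set by substrate control: in the ring-B chair with Br and Cl trans-diaxial and CH3 equatorial, the syn-axial C–Br bond shields one lobe of the cation, so the enolate carbon should bond equatorially, anti to Br and cis to Cl, while the centres at C4 (OEt) and C5 (CH3) form as mixtures and are erased in steps 7 and 8. The step needs cleavage of the cyclobutanone on the gem-dimethyl side (secured by the more substituted enolate), ring closure faster than proton transfer from the cation (non-basic counter-ion, hindered base as acid buffer, low temperature) and an untouched tertiary chloride (ionisation retarded inductively by the vicinal bromine and by the low temperature).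

Step 7
Reactants: 10 (6R,8S,9S)-8-bromo-9-chloro-4-ethoxy-1,1,5,9-tetramethylspiro[5.5]undecan-2-one
Product: 11 (6R,8S,9S)-8-bromo-9-chloro-1,1,5,9-tetramethylspiro[5.5]undec-3-en-2-one (both C5 epimers)
Conditions: p-TsOH·H2O (10 mol %), toluene, 60 °C
Reagents that add atoms: none
Why: Acid-catalysed β-elimination of ethanol from the β-alkoxy ketone through the enol should give the conjugated enone from both C4 epimers.

Step 8
Reactants: 11 (6R,8S,9S)-8-bromo-9-chloro-1,1,5,9-tetramethylspiro[5.5]undec-3-en-2-one
Product: 13 (6R,8S,9S)-8-bromo-9-chloro-1,1,5,9-tetramethylspiro[5.5]undec-4-en-2-one, via potassium dienolate 12 (not isolated)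
Conditions: KN(SiMe3)2 (1.3 equiv), THF, −78 °C; then AcOH (3 equiv), −78 °C
Reagents that add atoms: none
Why: γ-Deprotonation at C5 (the only acidic C–H, since C1 is quaternary) should give the linear dienolate from both epimers, and irreversible protonation at −78 °C occurs at the α-carbon (kinetic deconjugation of an enone), placing the trisubstituted alkene at C4=C5.

Step 9
Reactants: 13 (6R,8S,9S)-8-bromo-9-chloro-1,1,5,9-tetramethylspiro[5.5]undec-4-en-2-one
Product: 14 (2S,6R,8S,9S)-8-bromo-9-chloro-1,1,5,9-tetramethylspiro[5.5]undec-4-en-2-ol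
Conditions: (R)-2-methyl-CBS-oxazaborolidine (20 mol %), catecholborane (1.5 equiv), toluene, −40 °C; then MeOH, aq NaOH wash
Reagents that add atoms: none
Why: In this Corey–Bakshi–Shibata reduction the quaternary C1 is the large and C3H2 the small carbonyl substituent, so the (R)-catalyst should deliver hydride under reagent control to give the (2S)-alcohol, and catecholborane does not hydroborate the alkene at this temperature.

Step 10
Reactants: 14 (2S,6R,8S,9S)-8-bromo-9-chloro-1,1,5,9-tetramethylspiro[5.5]undec-4-en-2-ol
Product: 15 (4R,6R,8S,9S)-4,8-dibromo-9-chloro-1,5,5,9-tetramethylspiro[5.5]undec-1-ene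
Conditions: CBr4, P(n-C8H17)3, toluene, 70 °C
Reagents that add atoms: tetrabromomethane (BrC(Br)(Br)Br)
Why: In this Appel reaction bromide should displace the alkoxyphosphonium group by SN2 with inversion at the neopentylic carbon ((2S)-OH becomes (4R)-Br in the target numbering), the more nucleophilic trialkylphosphine being the reagent of choice for hindered secondary alcohols next to a gem-dimethyl carbon.

**Compound list**
1 | isobutyryl chloride | CC(C)C(Cl)=O | starting material
2 | ethyl vinyl ether | C=COCC | starting material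
3 | dimethylketene | CC(C)=C=O | intermediate
4 | 3-ethoxy-2,2-dimethylcyclobutan-1-one (racemic) | CCOC1CC(=O)C1(C)C | intermediate
5 | (R)-(+)-limonene | CC1=CC[C@@H](CC1)C(C)=C | starting material
6 | (1S,2S,4R)-2-bromo-1-chloro-1-methyl-4-(prop-1-en-2-yl)cyclohexane | C=C(C)[C@@H]1CC[C@](C)(Cl)[C@@H](Br)C1 | intermediate
7 | 1-[(1R,3S,4S)-3-bromo-4-chloro-4-methylcyclohexyl]ethan-1-one | CC(=O)[C@@H]1CC[C@](C)(Cl)[C@@H](Br)C1 | intermediate
8 | 1-[(3S,4S)-3-bromo-4-chloro-4-methylcyclohexylidene]ethyl trifluoromethanesulfonate (E/Z) | CC(OS(=O)(=O)C(F)(F)F)=C1CC[C@](C)(Cl)[C@@H](Br)C1 | intermediate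
9 | (1S,2S)-2-bromo-1-chloro-4-ethylidene-1-methylcyclohexane (E/Z) | CC=C1CC[C@](C)(Cl)[C@@H](Br)C1 | intermediate
10 | (6R,8S,9S)-8-bromo-9-chloro-4-ethoxy-1,1,5,9-tetramethylspiro[5.5]undecan-2-one (mixture at C4, C5) | CC1C(OCC)CC(=O)C(C)(C)[C@@]12CC[C@](C)(Cl)[C@@H](Br)C2 | intermediate
11 | (6R,8S,9S)-8-bromo-9-chloro-1,1,5,9-tetramethylspiro[5.5]undec-3-en-2-one (C5 epimers) | CC1C=CC(=O)C(C)(C)[C@@]12CC[C@](C)(Cl)[C@@H](Br)C2 | intermediate
12 | potassium (6R,8S,9S)-8-bromo-9-chloro-1,1,5,9-tetramethylspiro[5.5]undeca-2,4-dien-2-olate | CC1=CC=C([O-])C(C)(C)[C@@]12CC[C@](C)(Cl)[C@@H](Br)C2.[K+] | intermediate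
13 | (6R,8S,9S)-8-bromo-9-chloro-1,1,5,9-tetramethylspiro[5.5]undec-4-en-2-one | CC1=CCC(=O)C(C)(C)[C@@]12CC[C@](C)(Cl)[C@@H](Br)C2 | intermediate
14 | (2S,6R,8S,9S)-8-bromo-9-chloro-1,1,5,9-tetramethylspiro[5.5]undec-4-en-2-ol | CC1=CC[C@H](O)C(C)(C)[C@@]12CC[C@](C)(Cl)[C@@H](Br)C2 | intermediate
15 | (4R,6R,8S,9S)-4,8-dibromo-9-chloro-1,5,5,9-tetramethylspiro[5.5]undec-1-ene | CC1=CC[C@@H](Br)C(C)(C)[C@@]12CC[C@](C)(Cl)[C@@H](Br)C2 | target

**Totals**
Total step count: 10. Longest linear sequence: 9 steps (steps 2 to 10, from (R)-limonene).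

**Steps most likely to fail**

Step 6 (Proposed new method). What may go wrong: proton loss from the tertiary ring-B cation (ene-type, open-chain products) or migration of the alkene into the ring may outrun the enolate–cation ring closure, the Lewis acid may ionise the tertiary chloride, and the facial selectivity at the spiro carbon may erode. The fallback uses known chemistry (Stille coupling, Ireland–Claisen rearrangement, ring-closing metathesis); it sets out from 8 and comes back to the route at 13. Stille hydroxymethylation of 8 (Bu3SnCH2OH, Pd(PPh3)4, LiCl, dioxane, 90 °C) should give 2-[(3S,4S)-3-bromo-4-chloro-4-methylcyclohexylidene]propan-1-ol F1, and acylation (isobutyric anhydride, DMAP, Et3N, CH2Cl2) should give 2-[(3S,4S)-3-bromo-4-chloro-4-methylcyclohexylidene]propyl 2-methylpropanoate F2. Under Ireland–Claisen conditions (LiN(i-Pr)2, Me3SiCl, THF, −78 °C, then 60 °C) the ester should pass through the silyl ketene acetal [(1-{2-[(3S,4S)-3-bromo-4-chloro-4-methylcyclohexylidene]propoxy}-2-methylprop-1-en-1-yl)oxy]trimethylsilane F3, whose [3,3]-sigmatropic shift forms the C5–C6 bond between the two quaternary carbons, again anti to the axial C–Br, to give trimethylsilyl 2-[(1R,3S,4S)-3-bromo-4-chloro-4-methyl-1-(prop-1-en-2-yl)cyclohexyl]-2-methylpropanoate F4; dilute aqueous HCl then frees 2-[(1R,3S,4S)-3-bromo-4-chloro-4-methyl-1-(prop-1-en-2-yl)cyclohexyl]-2-methylpropanoic acid F5. Oxalyl chloride (cat. DMF, CH2Cl2) should give 2-[(1R,3S,4S)-3-bromo-4-chloro-4-methyl-1-(prop-1-en-2-yl)cyclohexyl]-2-methylpropanoyl chloride F6, which with MeNHOMe·HCl and pyridine gives 2-[(1R,3S,4S)-3-bromo-4-chloro-4-methyl-1-(prop-1-en-2-yl)cyclohexyl]-N-methoxy-N,2-dimethylpropanamide F7. Allylmagnesium bromide (THF, −78 to 0 °C) should give 2-[(1R,3S,4S)-3-bromo-4-chloro-4-methyl-1-(prop-1-en-2-yl)cyclohexyl]-2-methylhex-5-en-3-one F8, and ring-closing metathesis with the second-generation Grubbs catalyst (toluene, 80 °C) closes the C1=C2 bond of the target directly in the β,γ-position to give 13.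

Step 10. What may go wrong: the alkoxyphosphonium ion may ionise at the neopentylic carbon, with methyl migration, elimination or participation of the homoallylic double bond (retention) instead of clean SN2 inversion. The fallback makes the C4–Br bond with electrophilic bromine instead of by substitution; it sets out from 8 and comes back at 15. Negishi coupling of 8 with (4-methylpent-3-en-1-yl)zinc bromide (Pd(PPh3)4, THF, 50 °C) should give (1S,2S)-2-bromo-1-chloro-1-methyl-4-(6-methylhept-5-en-2-ylidene)cyclohexane F9. Bromonium-induced cation–olefin cyclisation of this diene with Et2SBr·SbCl5Br (MeNO2, −25 °C), the biogenetic type of ring closure of bromochamigrenes, should form C4–Br and C5–C6 together and, after proton loss from C2, give 15; isomers at C4 and C6 and the exocyclic-alkene isomer would have to be separated.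

Step 8. What may go wrong: the amide base may cause dehydrohalogenation in ring B, and the β,γ-enone may reconjugate during quench and isolation. The fallback deconjugates without strong base through the dienyl ester; it sets out from 11 and comes back at 13. Isopropenyl acetate with catalytic p-TsOH at reflux should give (6R,8S,9S)-8-bromo-9-chloro-1,1,5,9-tetramethylspiro[5.5]undeca-2,4-dien-2-yl acetate F10. NaBH4 in EtOH/THF at 0 °C cleaves the acetate, the dienolate is protonated at the α-carbon and the β,γ-enone is reduced before it can reconjugate, which should give (6R,8S,9S)-8-bromo-9-chloro-1,1,5,9-tetramethylspiro[5.5]undec-4-en-2-ol F11 as a mixture of C2 epimers. Dess–Martin periodinane (NaHCO3, CH2Cl2) then oxidises the mixture to 13 without moving the double bond.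

**Further compounds**
F1 | step 6 | 2-[(3S,4S)-3-bromo-4-chloro-4-methylcyclohexylidene]propan-1-ol (E/Z) | CC(CO)=C1CC[C@](C)(Cl)[C@@H](Br)C1
F2 | step 6 | 2-[(3S,4S)-3-bromo-4-chloro-4-methylcyclohexylidene]propyl 2-methylpropanoate (E/Z) | CC(C)C(=O)OCC(C)=C1CC[C@](C)(Cl)[C@@H](Br)C1
F3 | step 6 | [(1-{2-[(3S,4S)-3-bromo-4-chloro-4-methylcyclohexylidene]propoxy}-2-methylprop-1-en-1-yl)oxy]trimethylsilane (E/Z) | CC(C)=C(O[Si](C)(C)C)OCC(C)=C1CC[C@](C)(Cl)[C@@H](Br)C1
F4 | step 6 | trimethylsilyl 2-[(1R,3S,4S)-3-bromo-4-chloro-4-methyl-1-(prop-1-en-2-yl)cyclohexyl]-2-methylpropanoate | C[Si](C)(C)OC(=O)C(C)(C)[C@]1(C(C)=C)CC[C@](C)(Cl)[C@@H](Br)C1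
F5 | step 6 | 2-[(1R,3S,4S)-3-bromo-4-chloro-4-methyl-1-(prop-1-en-2-yl)cyclohexyl]-2-methylpropanoic acid | OC(=O)C(C)(C)[C@]1(C(C)=C)CC[C@](C)(Cl)[C@@H](Br)C1
F6 | step 6 | 2-[(1R,3S,4S)-3-bromo-4-chloro-4-methyl-1-(prop-1-en-2-yl)cyclohexyl]-2-methylpropanoyl chloride | ClC(=O)C(C)(C)[C@]1(C(C)=C)CC[C@](C)(Cl)[C@@H](Br)C1
F7 | step 6 | 2-[(1R,3S,4S)-3-bromo-4-chloro-4-methyl-1-(prop-1-en-2-yl)cyclohexyl]-N-methoxy-N,2-dimethylpropanamide | CON(C)C(=O)C(C)(C)[C@]1(C(C)=C)CC[C@](C)(Cl)[C@@H](Br)C1
F8 | step 6 | 2-[(1R,3S,4S)-3-bromo-4-chloro-4-methyl-1-(prop-1-en-2-yl)cyclohexyl]-2-methylhex-5-en-3-one | C=CCC(=O)C(C)(C)[C@]1(C(C)=C)CC[C@](C)(Cl)[C@@H](Br)C1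
F9 | step 10 | (1S,2S)-2-bromo-1-chloro-1-methyl-4-(6-methylhept-5-en-2-ylidene)cyclohexane (E/Z) | CC(C)=CCCC(C)=C1CC[C@](C)(Cl)[C@@H](Br)C1
F10 | step 8 | (6R,8S,9S)-8-bromo-9-chloro-1,1,5,9-tetramethylspiro[5.5]undeca-2,4-dien-2-yl acetate | CC1=CC=C(OC(C)=O)C(C)(C)[C@@]12CC[C@](C)(Cl)[C@@H](Br)C2
F11 | step 8 | (6R,8S,9S)-8-bromo-9-chloro-1,1,5,9-tetramethylspiro[5.5]undec-4-en-2-ol (C2 epimers) | CC1=CCC(O)C(C)(C)[C@@]12CC[C@](C)(Cl)[C@@H](Br)C2
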